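**Remark (assumption on the chemistry).** Positional numbering used throughout: macrolactone C1 (C=O) to C9 (O‑bearing CH, carries C10 methyl); butyrolactone carbonyl C1′ and α‑carbon C2′; furan C3′–C6′; side chain C7′–C10′ (C9′ is the carbinol). The SMILES is read as 3S,4S,9R,2′S,9′R, with H‑3, H‑4 and H‑2′ all on the same face of the butyrolactone (all‑cis).

## Analysis of the target

The skeleton is a ten‑membered lactone (ring O, C1–C9) with a ketone at C6. It is cis‑fused across C3–C4 to a γ‑butyrolactone (O–C3, C4–C2′, C1′), and C2′ carries a 2,5‑disubstituted furan. The C20 framework is a pseudo‑dimer: both halves end in an (R)‑CH3CH(O)CH2CH2 unit (C9/C10 and C9′/C10′). Three of the five stereocenters are contiguous (C3, C4, C2′) and all‑cis; the other two (C9, C9′) are remote and cannot be reached by induction from the triad. C2′–H is α to a lactone carbonyl and to the furan, so it epimerises easily, and the all‑cis arrangement is the crowded one; it has to be set kinetically and late. The C3 acyloxy group is β to the C1 ester (E1cB risk under base), and the furan is sensitive to electrophilic oxidants and strong acid. The real difficulties are the medium ring and the cis ring fusion on it, because facial selectivity on a flexible ten‑membered ring cannot be predicted.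

The feature the route exploits: C1 (lactone C=O) and C6 (ketone) are joined on one side through O–C9–C8–C7 and on the other through C2–C3–C4–C5. If C1 and C6 are reconnected by a C=C bond, the ten ring atoms plus C10 become the ring atoms plus methyl of a 2‑methylchroman whose benzene ring is C1–C6. C3 and C4 are then neighbours on a six‑membered ring, where a fused γ‑lactone is cis without effort.

## Retrosynthetic reasoning

**19 ⇒ 17 (bond C1–C6).** The target is the product of oxidative cleavage of the tetrasubstituted enol ether C1=C6 of tricycle 17. Cutting here removes the medium ring from the problem: 17 contains only five‑ and six‑membered rings and already holds all five stereocenters. The forward step must cleave one electron‑rich C=C in the presence of the furan and must not touch C2′–H.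

**17 ⇒ 15 (C2′–H).** In 15 the lactone α‑CH is the only acidic C–H, since the ketone is masked as the enol ether. Deprotonation and protonation from the convex face of the cis‑fused lactone give the all‑cis triad. This is done on the rigid tricycle, before the base‑sensitive β‑acyloxy ester exists.

**15 ⇒ 14 ⇒ 12 (C1–O9 enol ether, C3–O lactone, C4–H).** 15 is the cyclodehydration product of the δ‑hydroxy ketone 14. The lactone of 14 comes from intramolecular oxa‑Michael addition of the side‑chain acid to a cyclohex‑2‑enone, which can only give the cis fusion. That enone is reached from the β,γ‑unsaturated ketone 12 by an amine‑catalysed enantioselective double‑bond shift that sets C4. C3 is relayed from C4, and C2′ is later relayed from both.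

**12 ⇒ 10 (dearomatisation).** 12 is the Birch reduction and hydrolysis product of the chroman acid 10. The ring oxygen and both alkyl groups direct the reduction to the 5,8‑dihydro isomer, which places the isolated double bond exactly at C3=C4 and the enol ether at C1=C6. The regiochemistry of every later event is fixed by the arene substitution pattern.

**10 ⇒ 9 ⇒ 6 + 8, and 6 ⇒ 4 + 5 (both bonds at C2′).** The diarylacetic acid is assembled by two Friedel–Crafts reactions at one carbon: 5 onto the position of 4 para to oxygen, then the resulting benzylic alcohol 6 onto the free α‑position of furan 8. No protecting group is needed, and the C2′ configuration is irrelevant at this stage.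

**4 ⇒ 3 ⇒ 1 + 2, and 8 ⇒ 7.** The two remote (R)‑carbinol centres are not relayed. C9 is bought with epoxide 1, and C9′ is set by enzymatic reduction of ketone 7.

## Alternatives that were turned down

**Alternative 1: macrolactonisation (textbook).** Disconnection of the C1–O bond to C9 gives seco acid A1, which would be activated (Yamaguchi or Shiina conditions) and closed at high dilution. Turned down for these reasons:
- Ten‑membered lactonisation has the worst combination of strain and entropy, so diolides are expected.
- The C9 hydroxyl of A1 sits five atoms from the C6 ketone and is sequestered as a five‑membered hemiketal; the C9′ hydroxyl competes and would need protection.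
- Activating C1 makes C2–H acidic with the C3 acyloxy group β to it (E1cB opening of the butyrolactone), and the amine/DMAP medium epimerises C2′.
- The all‑cis triad would have to be built in an open chain by separate reagent‑controlled steps.

**Alternative 2: biomimetic tethered Michael addition on the preformed macrolide.** Disconnection of C4–C2′: the hydroxy enone macrolide A2 is esterified to furylacetate A3, and base closes the butyrolactone by 5‑exo Michael addition to C4. Turned down for these reasons:
- The cyclisation needs the C3–O bond perpendicular to the C4=C5 π system. The accessible conformer of an E‑cyclodecenone has H‑3 eclipsing the double bond (A1,3 strain) and C2 anticlinal, which leads to the trans ring fusion, as in open‑chain γ‑acyloxy enoates.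
- C2′ would equilibrate under the basic conditions.
- A2 still requires a separate medium‑ring synthesis and is a γ‑hydroxy enone prone to elimination.

**Alternative 3: ring‑closing metathesis at C7–C8.** Diene A4 (vinyl ketone plus the ester of (R)‑but‑3‑en‑2‑ol) would be closed to enone A5 and then reduced 1,4. Turned down for these reasons:
- An electron‑poor vinyl ketone closing a ten‑membered ring favours oligomers.
- A5 needs a chemoselective conjugate reduction beside a furan and an epimerisable C2′.
- The all‑cis lactone must again be made first without any relay, and two redox steps are added.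

Key step: step 11

## Route

**Step 1**
Reactants: 1 (R)-2-methyloxirane; 2 (2-bromobenzyl)magnesium bromide
Product: 3 (2R)-4-(2-bromophenyl)butan-2-ol
Conditions: CuI (10 mol%), THF/Et2O, −40 to 0 °C; aq. NH4Cl
Reagents that add atoms: none
Why: Cu‑catalysed SN2 opening of the epoxide at the unsubstituted carbon by the benzylic Grignard reagent; the stereocenter is not involved, so 3 keeps the R configuration of 1.

**Step 2**
Reactants: 3 (2R)-4-(2-bromophenyl)butan-2-ol
Product: 4 (2R)-2-methyl-3,4-dihydro-2H-chromene [(R)-2-methylchroman]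
Conditions: Pd(OAc)2 (3 mol%), 2-(di-tert-butylphosphino)-1,1′-binaphthyl (4 mol%), Cs2CO3, toluene, 70 °C
Reagents that add atoms: none
Why: intramolecular Pd‑catalysed C–O coupling (Buchwald–Hartwig etherification) of a secondary alcohol with the ortho aryl bromide; the carbinol C–O bond is not broken, so C2 stays R.

**Step 3**
Reactants: 4 (R)-2-methylchroman; 5 ethyl glyoxylate
Product: 6 ethyl 2-hydroxy-2-[(2R)-2-methyl-3,4-dihydro-2H-chromen-6-yl]acetate (both carbinol epimers)
Conditions: TiCl4 (1.1 equiv), CH2Cl2, −78 to −40 °C
Reagents that add atoms: none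
Why: Friedel–Crafts hydroxyalkylation; the Ti‑activated aldehyde attacks the position para to the ring oxygen (C6); the new carbinol centre is a mixture and is destroyed in step 5.

**Step 4**
Reactants: 7 4-(furan-2-yl)butan-2-one
Product: 8 (2R)-4-(furan-2-yl)butan-2-ol
Conditions: alcohol dehydrogenase (variant chosen by screening for the R alcohol 8), NADP+ (cat.), 2-propanol, phosphate buffer pH 7, 30 °C
Reagents that add atoms: none
Why: enzymatic reduction of a methyl ketone; the active site distinguishes methyl from the furylethyl group and delivers hydride to the face that gives the R alcohol.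

**Step 5**
Reactants: 6 ethyl 2-hydroxy-2-[(2R)-2-methylchroman-6-yl]acetate; 8 (2R)-4-(furan-2-yl)butan-2-ol
Product: 9 ethyl 2-{5-[(3R)-3-hydroxybutyl]furan-2-yl}-2-[(2R)-2-methyl-3,4-dihydro-2H-chromen-6-yl]acetate (both C2 epimers)
Conditions: Sc(OTf)3 (5 mol%), MeNO2, 0 °C to rt
Reagents that add atoms: none
Why: SN1‑type Friedel–Crafts alkylation; ionisation of the benzylic alcohol gives a cation stabilised by the para ring oxygen, which is trapped at the free α‑position of the 2‑alkylfuran; the diarylmethine centre (later C2′) forms as a mixture and is corrected in step 10.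

**Step 6**
Reactants: 9 ethyl diarylacetate
Product: 10 2-{5-[(3R)-3-hydroxybutyl]furan-2-yl}-2-[(2R)-2-methyl-3,4-dihydro-2H-chromen-6-yl]acetic acid
Conditions: LiOH, THF/H2O, rt; then 1 M HCl to pH 3
Reagents that add atoms: lithium hydroxide, [Li+].[OH-]
Why: saponification; the free carboxylate is needed because an ester would be reduced in step 7.

**Step 7**
Reactants: 10 diarylacetic acid
Product: 12 2-{5-[(3R)-3-hydroxybutyl]furan-2-yl}-2-{5-[(3R)-3-hydroxybutyl]-4-oxocyclohex-1-en-1-yl}acetic acid (epimers at ring C5 and at C2; in equilibrium with its cyclic hemiketal), via dihydrochromene acid 11 (not isolated)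
Conditions: Li, NH3(l)/THF, t-BuOH, −78 °C; NH4Cl; then aq. oxalic acid, THF, 0 °C
Reagents that add atoms: water, O
Why: Birch reduction puts the ether oxygen and both alkyl groups on sp2 carbons (5,8‑dihydro isomer), while the carboxylate and the alkylfuran (harder to reduce than the arene) should survive; mild oxalic acid hydrolysis then opens the cyclic enol ether to the δ‑hydroxy ketone without moving the β,γ double bond.

**Step 8**
Reactants: 12 β,γ-unsaturated keto acid
Product: 14 (3aS,7aS)-3-{5-[(3R)-3-hydroxybutyl]furan-2-yl}-5-[(3R)-3-hydroxybutyl]hexahydro-1-benzofuran-2,6-dione (cis-fused; epimers at C3 and C5), via conjugated enone acid 13 (not isolated)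
Conditions: 9-amino-9-deoxy-epi-cinchona primary amine catalyst (10 mol%; pseudo-enantiomer chosen to give the 1R enone), toluene, 0 °C to rt
Reagents that add atoms: none
Why: catalytic enantioselective β,γ→α,β olefin isomerisation of a cyclohex‑3‑enone (iminium, dienamine, γ‑protonation by the protonated quinuclidine) sets the γ‑carbon (C3a, macrolide C4) under catalyst control with the substrate's own CO2H as acid cocatalyst; the tethered acid then adds to the enone by 5‑exo‑trig oxa‑Michael addition on the only face it can reach, so C7a (macrolide C3) is set cis by the substrate.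

**Step 9**
Reactants: 14 keto lactone
Product: 15 (3aS,7R,9aS)-3-{5-[(3R)-3-hydroxybutyl]furan-2-yl}-7-methyl-3,3a,4,5,6,7,9,9a-octahydro-2H-furo[3,2-g]chromen-2-one (both C3 epimers)
Conditions: PPTS (10 mol%), benzene, 4 Å MS, 50 °C, high dilution; chromatography removes the minor ring-fusion diastereomer
Reagents that add atoms: none
Why: acid‑catalysed cyclodehydration of a δ‑hydroxy ketone to the more substituted (tetrasubstituted) cyclic enol ether; this removes the epimeric centre next to the ketone and the base‑labile β‑acyloxy ketone, and because C7 is fixed the product of imperfect catalyst control in step 8 is a separable diastereomer.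

**Step 10**
Reactants: 15 tricyclic lactone (C3 epimers)
Product: 17 (3S,3aS,7R,9aS)-3-{5-[(3R)-3-hydroxybutyl]furan-2-yl}-7-methyl-3,3a,4,5,6,7,9,9a-octahydro-2H-furo[3,2-g]chromen-2-one, via dilithium enolate 16 (not isolated)
Conditions: LDA (2.3 equiv), THF, −78 °C; 2,6-di-tert-butylphenol (4 equiv), −78 °C; aq. NH4Cl
Reagents that add atoms: none
Why: the lactone α‑CH is the only acidic C–H, so both epimers converge on one enolate; kinetic protonation by a bulky phenol from the convex face of the cis‑fused bicyclic lactone puts H‑3 cis to H‑3a and H‑9a and the furyl group on the concave face, which is the all‑cis triad of the target.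

**Step 11**
Reactants: 17 all-cis tricyclic enol ether lactone
Product: 19 cordycicadin B [(3S,4S,9R,2′S,9′R); ten-membered 6-oxo lactone cis-fused at C3–C4 to the 2′-furyl γ-butyrolactone], via hemiketal diol 18 (not isolated)
Conditions: OsO4 (5 mol%), NaIO4 (4 equiv), 2,6-lutidine (2 equiv), dioxane/H2O 3:1, rt
Reagents that add atoms: osmium tetroxide, O=[Os](=O)(=O)=O; sodium periodate, [Na+].[O-][I](=O)(=O)=O
Why: Lemieux–Johnson oxidation of an enol ether: OsO4 adds to the electron‑rich tetrasubstituted C4a=C8a bond (macrolide C6=C1), the osmate ester is hydrolysed to α‑hydroxy hemiketal 18, and periodate cleaves its vicinal diol and re‑oxidises osmium. The closest known reaction type is the oxidative cleavage of 2,3‑fused dihydropyrans (hexahydrochromenes) to ten‑membered keto lactones; the hemiketal carbon becomes the lactone carbonyl C1 and the tertiary carbinol becomes the ketone C6. No ring is closed: the ten‑membered ring appears by scission of the bond shared by the two six‑membered rings, so no cyclisation entropy or transannular strain is paid in a bond‑forming transition state. No stereocenter is created and both faces of the enol ether give the same product; C3, C4, C2′, C9 and C9′ are carried over unchanged, and the cis fusion is inherited from the six‑membered ring. The selectivity needed is enol ether over furan: the aromatic furan should be inert to catalytic OsO4 and to periodate, whereas ozone, peracids or RuO4 would attack it. 2,6‑Lutidine keeps the medium neutral, which prevents acid hydration of the enol ether (a dead end) and is far too weak a base to epimerise C2′–H or to eliminate the C3 acyloxy group.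

## Compound list

1 | (R)-2-methyloxirane | C[C@@H]1CO1 | starting material
2 | (2-bromobenzyl)magnesium bromide | Br[Mg]Cc1ccccc1Br | starting material
3 | (2R)-4-(2-bromophenyl)butan-2-ol | C[C@@H](O)CCc1ccccc1Br | intermediate
4 | (2R)-2-methyl-3,4-dihydro-2H-chromene | C[C@@H]1CCc2ccccc2O1 | intermediate
5 | ethyl glyoxylate | CCOC(=O)C=O | starting material
6 | ethyl 2-hydroxy-2-[(2R)-2-methyl-3,4-dihydro-2H-chromen-6-yl]acetate (carbinol epimers) | C[C@@H]1CCc2cc(ccc2O1)C(O)C(=O)OCC | intermediate
7 | 4-(furan-2-yl)butan-2-one | CC(=O)CCc1ccco1 | starting material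
8 | (2R)-4-(furan-2-yl)butan-2-ol | C[C@@H](O)CCc1ccco1 | intermediate
9 | ethyl 2-{5-[(3R)-3-hydroxybutyl]furan-2-yl}-2-[(2R)-2-methyl-3,4-dihydro-2H-chromen-6-yl]acetate (C2 epimers) | C[C@@H]1CCc2cc(ccc2O1)C(C(=O)OCC)c1ccc(CC[C@@H](C)O)o1 | intermediate
10 | 2-{5-[(3R)-3-hydroxybutyl]furan-2-yl}-2-[(2R)-2-methyl-3,4-dihydro-2H-chromen-6-yl]acetic acid (C2 epimers) | C[C@@H]1CCc2cc(ccc2O1)C(C(=O)O)c1ccc(CC[C@@H](C)O)o1 | intermediate
11 | 2-{5-[(3R)-3-hydroxybutyl]furan-2-yl}-2-[(2R)-2-methyl-3,4,5,8-tetrahydro-2H-chromen-6-yl]acetic acid | C[C@@H]1CCC2=C(O1)CC=C(C2)C(C(=O)O)c1ccc(CC[C@@H](C)O)o1 | intermediate (not isolated)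
12 | 2-{5-[(3R)-3-hydroxybutyl]furan-2-yl}-2-{5-[(3R)-3-hydroxybutyl]-4-oxocyclohex-1-en-1-yl}acetic acid | C[C@@H](O)CCC1CC(=CCC1=O)C(C(=O)O)c1ccc(CC[C@@H](C)O)o1 | intermediate
13 | 2-{5-[(3R)-3-hydroxybutyl]furan-2-yl}-2-{(1R)-5-[(3R)-3-hydroxybutyl]-4-oxocyclohex-2-en-1-yl}acetic acid | C[C@@H](O)CCC1C[C@H](C=CC1=O)C(C(=O)O)c1ccc(CC[C@@H](C)O)o1 | intermediate (not isolated)
14 | (3aS,7aS)-3-{5-[(3R)-3-hydroxybutyl]furan-2-yl}-5-[(3R)-3-hydroxybutyl]hexahydro-1-benzofuran-2,6-dione | C[C@@H](O)CCC1C[C@@H]2[C@H](CC1=O)OC(=O)C2c1ccc(CC[C@@H](C)O)o1 | intermediate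
15 | (3aS,7R,9aS)-3-{5-[(3R)-3-hydroxybutyl]furan-2-yl}-7-methyl-3,3a,4,5,6,7,9,9a-octahydro-2H-furo[3,2-g]chromen-2-one (C3 epimers) | C[C@@H]1CCC2=C(O1)C[C@@H]3OC(=O)C(c4ccc(CC[C@@H](C)O)o4)[C@@H]3C2 | intermediate
16 | dilithium enolate–alkoxide of 15 | C[C@@H]1CCC2=C(O1)C[C@@H]3OC([O-])=C(c4ccc(CC[C@@H](C)[O-])o4)[C@@H]3C2.[Li+].[Li+] | intermediate (not isolated)
17 | (3S,3aS,7R,9aS)-3-{5-[(3R)-3-hydroxybutyl]furan-2-yl}-7-methyl-3,3a,4,5,6,7,9,9a-octahydro-2H-furo[3,2-g]chromen-2-one | C[C@@H]1CCC2=C(O1)C[C@@H]3OC(=O)[C@H](c4ccc(CC[C@@H](C)O)o4)[C@@H]3C2 | intermediate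
18 | (3S,3aS,7R,9aS)-4a,8a-dihydroxy-3-{5-[(3R)-3-hydroxybutyl]furan-2-yl}-7-methyldecahydro-2H-furo[3,2-g]chromen-2-one | C[C@@H]1CCC2(O)C(O)(O1)C[C@@H]3OC(=O)[C@H](c4ccc(CC[C@@H](C)O)o4)[C@@H]3C2 | intermediate (not isolated)
19 | cordycicadin B (3S,4S,9R,2′S,9′R) | C[C@@H]1CCC(=O)C[C@@H]2[C@H](CC(=O)O1)OC(=O)[C@@H]2c1ccc(CC[C@@H](C)O)o1 | target

## Step count and least certain steps

Total: 11 steps. Longest linear sequence: 10 steps (steps 1–3 and 5–11, from 1). No protecting groups are used.

**Step 11 (key step).** What may go wrong: osmylation of the hindered tetrasubstituted enol ether may be slow, so that oxidation of the furan or hydration of the enol ether competes. Fallback, from 17 back to 19: separate oxygenation from cleavage and drop osmium. Electrophilic epoxidation with dimethyldioxirane at −78 °C, where the enol ether is by far the most nucleophilic π bond, should give the epoxy ketal F1. Hydrolysis in moist THF gives diol 18, now isolated. NaIO4, which does not attack furans, then cleaves 18 to 19.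

**Step 8.** What may go wrong: weak or wrong‑sense catalyst control in the γ‑protonation (α′‑branched ketone, free acid, hemiketal equilibrium), or erosion by reversible dienamine formation. Fallback, from 12 back to 15: give up catalyst control and use the fixed C7 and C9′ centres for separation. TsOH (cat.) in refluxing benzene with removal of water should convert 12 directly into 15 and its ring‑fusion diastereomer, the (3aR,7R,9aR)‑lactone F2, in comparable amounts. These are diastereomers and are separated by chromatography. F2 is returned to the acid conditions, where ring opening to the dienyl ether and re‑closure should re‑equilibrate it.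

**Step 7.** What may go wrong: partial reduction of the furan, or poor solubility of the dilithium salt giving incomplete reduction. Fallback, from 6 back to 17: attach the furan after dearomatisation.
- Ionic hydrogenation of 6 (Et3SiH, TFA) gives ethyl 2-[(2R)-2-methylchroman-6-yl]acetate F3; LiOH gives the acid F4.
- Li/NH3 gives the dihydrochromene acid F5 (not isolated), and oxalic acid gives the β,γ‑unsaturated keto acid F6.
- The amine catalyst of step 8 gives, through the (1S)‑enone acid F7 (not isolated), the cis keto lactone F8; PPTS gives the aryl‑free tricyclic lactone F9.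
- F9 has a single acidic CH2. Its lithium enolate (LiHMDS, 3.3 equiv) is arylated under Pd(dba)2/P(t‑Bu)3 with 2-bromo-5-[(3R)-3-hydroxybutyl]furan F10 (from 8 with NBS, DMF, −20 °C).
- The arylated lactone is deprotonated in situ to 16, and the quench of step 10 gives 17.

**Step 10.** What may go wrong: insufficient facial selectivity, or equilibration to the exo epimer during the quench. Fallback, from 15 back to 19: postpone the correction. The conditions of step 11 applied to 15 give 19 together with its 2′‑epimer F11. LiHMDS (2.1 equiv, −78 °C) forms the aryl‑stabilised lactone enolate as the thermodynamic sink, and the same bulky phenol protonates it on the macrocycle, where the two cis ring arms at C3 and C4 shield one face.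

## Further compounds

F1 | step 11 | (3S,3aS,7R,9aS)-4a,8a-epoxy-3-{5-[(3R)-3-hydroxybutyl]furan-2-yl}-7-methyldecahydro-2H-furo[3,2-g]chromen-2-one | C[C@@H]1CCC23OC2(O1)C[C@@H]4OC(=O)[C@H](c5ccc(CC[C@@H](C)O)o5)[C@@H]4C3
F2 | step 8 | (3aR,7R,9aR)-3-{5-[(3R)-3-hydroxybutyl]furan-2-yl}-7-methyl-3,3a,4,5,6,7,9,9a-octahydro-2H-furo[3,2-g]chromen-2-one | C[C@@H]1CCC2=C(O1)C[C@H]3OC(=O)C(c4ccc(CC[C@@H](C)O)o4)[C@H]3C2
F3 | step 7 | ethyl 2-[(2R)-2-methyl-3,4-dihydro-2H-chromen-6-yl]acetate | C[C@@H]1CCc2cc(ccc2O1)CC(=O)OCC
F4 | step 7 | 2-[(2R)-2-methyl-3,4-dihydro-2H-chromen-6-yl]acetic acid | C[C@@H]1CCc2cc(ccc2O1)CC(=O)O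
F5 | step 7 | 2-[(2R)-2-methyl-3,4,5,8-tetrahydro-2H-chromen-6-yl]acetic acid | C[C@@H]1CCC2=C(O1)CC=C(C2)CC(=O)O
F6 | step 7 | 2-{5-[(3R)-3-hydroxybutyl]-4-oxocyclohex-1-en-1-yl}acetic acid | C[C@@H](O)CCC1CC(=CCC1=O)CC(=O)O
F7 | step 7 | 2-{(1S)-5-[(3R)-3-hydroxybutyl]-4-oxocyclohex-2-en-1-yl}acetic acid | C[C@@H](O)CCC1C[C@H](C=CC1=O)CC(=O)O
F8 | step 7 | (3aS,7aS)-5-[(3R)-3-hydroxybutyl]hexahydro-1-benzofuran-2,6-dione | C[C@@H](O)CCC1C[C@@H]2[C@H](CC1=O)OC(=O)C2
F9 | step 7 | (3aS,7R,9aS)-7-methyl-3,3a,4,5,6,7,9,9a-octahydro-2H-furo[3,2-g]chromen-2-one | C[C@@H]1CCC2=C(O1)C[C@@H]3OC(=O)C[C@@H]3C2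
F10 | step 7 | 2-bromo-5-[(3R)-3-hydroxybutyl]furan | C[C@@H](O)CCc1ccc(Br)o1
F11 | step 10 | 2′-epi-cordycicadin B (3S,4S,9R,2′R,9′R) | C[C@@H]1CCC(=O)C[C@@H]2[C@H](CC(=O)O1)OC(=O)[C@H]2c1ccc(CC[C@@H](C)O)o1
A1 | alternative 1 | seco acid: 2-[(2S,3S,4S)-4-{5-[(3R)-3-hydroxybutyl]furan-2-yl}-3-[(5R)-5-hydroxy-2-oxohexyl]-5-oxotetrahydrofuran-2-yl]acetic acid | C[C@@H](O)CCC(=O)C[C@@H]1[C@H](CC(=O)O)OC(=O)[C@@H]1c1ccc(CC[C@@H](C)O)o1
A2 | alternative 2 | (3S,9R,4E)-3-hydroxy-9-methyl-6-oxonon-4-en-9-olide | C[C@@H]1CCC(=O)/C=C/[C@H](CC(=O)O1)O
A3 | alternative 2 | 3-O-(2-{5-[(3R)-3-hydroxybutyl]furan-2-yl}acetyl) ester of A2 | C[C@@H]1CCC(=O)/C=C/[C@H](CC(=O)O1)OC(=O)Cc1ccc(CC[C@@H](C)O)o1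
A4 | alternative 3 | (R)-but-3-en-2-yl 2-[(2S,3S,4S)-4-{5-[(3R)-3-hydroxybutyl]furan-2-yl}-5-oxo-3-(2-oxobut-3-en-1-yl)tetrahydrofuran-2-yl]acetate | C=CC(=O)C[C@@H]1[C@H](CC(=O)O[C@H](C)C=C)OC(=O)[C@@H]1c1ccc(CC[C@@H](C)O)o1
A5 | alternative 3 | 7,8-didehydrocordycicadin B | C[C@@H]1C=CC(=O)C[C@@H]2[C@H](CC(=O)O1)OC(=O)[C@@H]2c1ccc(CC[C@@H](C)O)o1
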